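**Retrosynthetic overview**
1. Target 8 ⇐ pentaol 7 by site-selective tribenzoylation (O7, O3, O6).
2. 7 ⇐ dienyl alcohol 4 by hydroxyl-directed syn-dihydroxylation of C1=C6 on the face opposite the 2,3-acetonide (sets C1 and C6).
3. 4 ⇐ cis-dihydrodiol ester 2 by acetonide formation and ester reduction.
4. 2 ⇐ methyl benzoate 1 by enzymatic dearomatising cis-dihydroxylation (sets C2, C3 and the absolute configuration), mirroring the oxygenase dearomatisation of a benzoate ring in the presumed biosynthesis.
5. Ring order: the six-membered carbocycle is the only ring of the target; it is not built but carved from the benzoate ring in step 1. The dioxolane of step 2 is a temporary ring.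

Assumption: locants follow the target (C1 quaternary carbinol, C2 CH(OH), C3 CH(OBz) next to C2, C4=C5 alkene, C6 CH(OBz) next to C1, C7 exocyclic CH2; "Ox" is the oxygen on Cx), and the toluene-dioxygenase strain E. coli JM109(pDTG601A) is at hand.

**Step 1**
Reactants: 1 methyl benzoate
Product: 2 methyl (5S,6R)-5,6-dihydroxycyclohexa-1,3-diene-1-carboxylate
Conditions: E. coli JM109(pDTG601A) whole cells (toluene dioxygenase, IPTG-induced), air, glucose feed, mineral-salts medium pH 7, 30 °C; EtOAc extraction
Reagents that add atoms: dioxygen, O=O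
Why: Enzymatic arene cis-dihydroxylation by toluene dioxygenase (a Rieske non-haem iron dioxygenase) is a described whole-cell reaction of benzoate esters that adds both atoms of O2 to one face of the ortho/meta bond, so the enzyme alone fixes C6 (R) and C5 (S) of 2 (the future C2 and C3) as essentially one enantiomer.

**Step 2**
Reactants: 2 methyl (5S,6R)-5,6-dihydroxycyclohexa-1,3-diene-1-carboxylate
Product: 3 methyl (3aR,7aS)-2,2-dimethyl-3a,7a-dihydro-1,3-benzodioxole-4-carboxylate
Conditions: Me2C(OMe)2, TsOH·H2O (cat.), acetone, 0 °C to rt, 30 min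
Reagents that add atoms: 2,2-dimethoxypropane, COC(C)(C)OC
Why: Acid-catalysed transacetalisation (acetonide formation) of the cis-diol gives the cis-fused dioxolane without touching either stereocentre, stops dehydration to a phenol and screens the lower face of the diene for step 4.

**Step 3**
Reactants: 3 methyl (3aR,7aS)-2,2-dimethyl-3a,7a-dihydro-1,3-benzodioxole-4-carboxylate
Product: 4 [(3aR,7aS)-2,2-dimethyl-3a,7a-dihydro-1,3-benzodioxol-4-yl]methanol
Conditions: iBu2AlH (2.5 equiv), CH2Cl2, −78 °C; aq. KNaC4H4O6 (potassium sodium tartrate) work-up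
Reagents that add atoms: none
Why: iBu2AlH 1,2-reduction of the conjugated ester at −78 °C gives the primary dienyl alcohol (ester-to-alcohol reduction), while the acetonide and both stereocentres are inert to hydride.

**Step 4**
Reactants: 4 [(3aR,7aS)-2,2-dimethyl-3a,7a-dihydro-1,3-benzodioxol-4-yl]methanol
Product: 7 (1S,2S,3S,6S)-1-(hydroxymethyl)cyclohex-4-ene-1,2,3,6-tetrol, via cyclic osmate ester 5 (not isolated), via acetonide triol 6 (not isolated)
Conditions: OsO4 (1.05 equiv), TMEDA (1.1 equiv), CH2Cl2, −78 °C; then conc. aq. HCl, MeOH, rt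
Reagents that add atoms: osmium tetroxide, O=[Os](=O)(=O)=O
Why: Donohoe-type hydrogen-bond-directed dihydroxylation, in which the OsO4·TMEDA complex is held by the C7 hydroxyl and so adds syn ([3+2]) to the neighbouring, more electron-rich C1=C6 bond rather than to C4=C5, on the face opposite the acetonide, which sets C1 and C6 with O1 and O6 cis to each other and trans to O2 and O3, after which methanolic HCl frees the diol from hexavalent osmium and removes the acetonide.

**Step 5**
Reactants: 7 (1S,2S,3S,6S)-1-(hydroxymethyl)cyclohex-4-ene-1,2,3,6-tetrol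
Product: 8 [(1R,2S,3S,6S)-3,6-bis(benzoyloxy)-1,2-dihydroxycyclohex-4-en-1-yl]methyl benzoate (target)
Conditions: BzCl (3.1 equiv, slow addition), pyridine, CH2Cl2, −40 to 0 °C
Reagents that add atoms: benzoyl chloride, O=C(Cl)c1ccccc1
Why: Site-selective acylation (nucleophilic acyl substitution) should take the primary O7 first and then the two allylic, pseudo-equatorial secondary hydroxyls O3 and O6, leaving free the axial O2 hydroxyl (wedged between quaternary C1 and the acylated C3) and the tertiary O1 hydroxyl, with no stereocentre involved.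

**Compound list**
1 | methyl benzoate | COC(=O)c1ccccc1 | starting material
2 | methyl (5S,6R)-5,6-dihydroxycyclohexa-1,3-diene-1-carboxylate (cis-diol) | COC(=O)C1=CC=C[C@H](O)[C@@H]1O | intermediate
3 | methyl (3aR,7aS)-2,2-dimethyl-3a,7a-dihydro-1,3-benzodioxole-4-carboxylate (acetonide of 2) | COC(=O)C1=CC=C[C@@H]2OC(C)(C)O[C@H]12 | intermediate
4 | [(3aR,7aS)-2,2-dimethyl-3a,7a-dihydro-1,3-benzodioxol-4-yl]methanol | OCC1=CC=C[C@@H]2OC(C)(C)O[C@H]12 | intermediate
5 | cyclic osmate ester of 6: OsO2(TMEDA) unit of hexavalent osmium bridging O1 and O6 on the face opposite the acetonide, 7-OH free | OC[C@]12O[Os-2]3(=O)(=O)(O[C@H]1C=C[C@@H]1OC(C)(C)O[C@H]21)[N+](C)(C)CC[N+]3(C)C | intermediate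
6 | (3aS,4S,5S,7aS)-4-(hydroxymethyl)-2,2-dimethyl-3a,4,5,7a-tetrahydro-1,3-benzodioxole-4,5-diol (acetonide triol; 4,5-diol cis, anti to the dioxolane) | OC[C@]1(O)[C@@H](O)C=C[C@@H]2OC(C)(C)O[C@H]12 | intermediate
7 | (1S,2S,3S,6S)-1-(hydroxymethyl)cyclohex-4-ene-1,2,3,6-tetrol (1-OH cis to 6-OH, both trans to the cis-2,3-diol) | OC[C@]1(O)[C@@H](O)C=C[C@H](O)[C@@H]1O | intermediate
8 | [(1R,2S,3S,6S)-3,6-bis(benzoyloxy)-1,2-dihydroxycyclohex-4-en-1-yl]methyl benzoate | O=C(OC[C@]1(O)[C@@H](OC(=O)c2ccccc2)C=C[C@H](OC(=O)c2ccccc2)[C@@H]1O)c1ccccc1 | target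

**Totals**
Total step count: 5. Longest linear sequence: 5 steps (1 to 8, fully linear).

**Steps most likely to fail, with fallbacks**

Step 1 (low titre of ester-substituted diols; 2 dehydrates easily). This fallback replaces 1 itself, so it sets out from no numbered compound but from purchased bromobenzene (Brc1ccccc1), and it comes back to the route at 3. The carbon C7 is then brought in by carbonylation after the dearomatisation. Bromobenzene is fed to the same cells, an oxidation that runs at high titre and whose product is also sold, to give (1S,2S)-3-bromocyclohexa-3,5-diene-1,2-diol F1. Acetonide formation as in step 2 gives (3aS,7aS)-4-bromo-2,2-dimethyl-3a,7a-dihydro-1,3-benzodioxole F2. Methoxycarbonylation of the vinyl bromide (Pd(OAc)2, PPh3, CO 1 atm, MeOH, Et3N, DMF, 60 °C) gives 3.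

Step 4 (attack at C4=C5 or bis-osmylation; handling of the polar pentaol). The fallback sets out from 4 and comes back at 6, replacing osmylation by epoxidation and a retentive epoxide opening. Hydroxyl-directed epoxidation (VO(acac)2 cat., t-BuOOH, CH2Cl2, 0 °C) of the C1=C6 bond on the face opposite the acetonide gives the epoxy alcohol F3. Pd(PPh3)4 (zerovalent palladium, cat.) under CO2 (1 atm) in THF ionises the vinyl epoxide with inversion, and the carbonate formed from the C1 alkoxide closes on C6 with a second inversion, giving the cis-1,6-cyclic carbonate F4. K2CO3 in MeOH cleaves the carbonate to 6, which goes on to 7 in methanolic HCl as in step 4.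

Step 5 (O6 versus O2 selectivity, over-acylation, acyl migration). The fallback sets out from 6 and comes back at 8, replacing the one-pot tribenzoylation by a stepwise acylation under acetonide control. For this, 6 is isolated by cleaving 5 with ethylenediamine in CH2Cl2 in place of methanolic HCl. BzCl (2.2 equiv), pyridine and DMAP at 0 °C give the acetonide 6,7-dibenzoate F5, the tertiary hydroxyl staying free. Aqueous AcOH (80%, 40 °C) removes the acetonide to give the triol dibenzoate F6. A stannylene acetal across the cis-2,3-diol (Bu2SnO, MeOH, reflux) followed by BzCl (1.05 equiv) and Et3N at 0 °C acylates the equatorial allylic O3 only and gives 8.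

**Further compounds**
F1 | step 1 | (1S,2S)-3-bromocyclohexa-3,5-diene-1,2-diol | BrC1=CC=C[C@H](O)[C@@H]1O
F2 | step 1 | (3aS,7aS)-4-bromo-2,2-dimethyl-3a,7a-dihydro-1,3-benzodioxole | BrC1=CC=C[C@@H]2OC(C)(C)O[C@H]12
F3 | step 4 | epoxy alcohol: C1–C6 epoxide of 4 on the face opposite the acetonide, 7-OH free | OC[C@]12O[C@H]1C=C[C@@H]1OC(C)(C)O[C@H]21
F4 | step 4 | cis-1,6-cyclic carbonate of 6 (carbonate on the face opposite the acetonide, 7-OH free) | OC[C@]12OC(=O)O[C@H]1C=C[C@@H]1OC(C)(C)O[C@H]21
F5 | step 5 | [(3aS,4S,5S,7aS)-5-(benzoyloxy)-4-hydroxy-2,2-dimethyl-3a,4,5,7a-tetrahydro-1,3-benzodioxol-4-yl]methyl benzoate | O=C(OC[C@]1(O)[C@@H](OC(=O)c2ccccc2)C=C[C@@H]2OC(C)(C)O[C@H]12)c1ccccc1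
F6 | step 5 | [(1R,2S,3S,6S)-6-(benzoyloxy)-1,2,3-trihydroxycyclohex-4-en-1-yl]methyl benzoate | O=C(OC[C@]1(O)[C@@H](OC(=O)c2ccccc2)C=C[C@H](O)[C@@H]1O)c1ccccc1
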